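**Plan**

1. Locants (elemane numbering): cyclohexane C5–C10 (C5 carries the acrolein unit C3/C4/C15, C6 the acetate, C7–C8 the lactone fusion, C9 the angelate, C10 the methyl C14 and the vinyl group C1=C2); lactone C11(=C13)–C12.
2. Retrosynthesis: the enal oxidation level, the angelate and the lactone C–O bond are removed first. The ring bonds C9–C10 and C7–C8 are then cut together, which unravels the carbocycle to the acyclic compound 24 with only C5 and C6 stereogenic. 24 is cut further at C7=C11, at C2–B, at C10–CH3 and at C5–C10, back to a five-carbon dienol.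
3. Enabling feature: C8 and C9 both carry oxygen, C7 is allylic to the C11=C13 methylene and C10 is allylic to the C1=C2 vinyl group. An enol ether C13–O–C9H=C8H–OSi can therefore hand C8 to C7 by a [3,3] shift that unmasks C9 as an aldehyde, and a C2 allylboronate then attacks that aldehyde through C10.
4. Forward order: open chain first (epoxide, alkyne, (Z)-allyl unit, (Z)-enoate carrying the enol ether), then the cyclohexane in the key step, then the γ-lactone, the angelate and last the enal.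
5. Stereochemistry: C6 from a Sharpless epoxidation and C5 from invertive opening of that epoxide. C7–C10 are all set in the key step from three alkene geometries (lactone-enforced (Z)-allyl unit, Still–Gennari (Z)-enoate, (Z)-enol ether) through chair transition states, with A(1,3) strain at C6 choosing the alkene face.

Key step: step 17

Step 1
Reactants: 1 2-bromoprop-1-ene; 2 prop-2-yn-1-ol
Product: 3 4-methylpent-4-en-2-yn-1-ol
Conditions: PdCl2(PPh3)2 (cat.), CuI (cat.), Et2NH, rt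
Reagents that add atoms: none
Why: Sonogashira coupling of a vinyl bromide with a terminal alkyne, a standard route to conjugated enynols; no stereocentre is formed.

Step 2
Reactants: 3 4-methylpent-4-en-2-yn-1-ol
Product: 4 (2Z)-4-methylpenta-2,4-dien-1-ol
Conditions: H2 (1 atm), Pd on CaCO3 poisoned with Pb(OAc)2 (Lindlar catalyst), quinoline, EtOAc, rt
Reagents that add atoms: none
Why: Lindlar semi-hydrogenation delivers both hydrogens to one face of the alkyne and should give the (Z)-alkene, the uptake being stopped after one equivalent to spare the 1,1-disubstituted alkene.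

Step 3
Reactants: 4 (2Z)-4-methylpenta-2,4-dien-1-ol
Product: 5 [(2R,3S)-3-(prop-1-en-2-yl)oxiran-2-yl]methanol
Conditions: Ti(OiPr)4 (cat.), D-(−)-diethyl tartrate (cat.), t-BuOOH, 4 Å MS, CH2Cl2, −20 °C
Reagents that add atoms: tert-butyl hydroperoxide, CC(C)(C)OO
Why: Sharpless asymmetric epoxidation; the hydroxyl group directs the titanium tartrate peroxide to the allylic C5=C6 bond only, and the D-(−)-tartrate should deliver oxygen to the face that gives the (2R,3S)-cis-epoxide, which fixes the future C6–O configuration.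

Step 4
Reactants: 5 [(2R,3S)-3-(prop-1-en-2-yl)oxiran-2-yl]methanol
Product: 6 triethyl{[(2R,3S)-3-(prop-1-en-2-yl)oxiran-2-yl]methoxy}silane
Conditions: Et3SiCl, imidazole, CH2Cl2, 0 °C
Reagents that add atoms: chlorotriethylsilane, CC[Si](Cl)(CC)CC
Why: silylation of the primary alcohol under neutral buffered conditions that should leave the vinyl epoxide intact; the ether later serves as a masked C7 aldehyde.

Step 5
Reactants: 6 triethyl{[(2R,3S)-3-(prop-1-en-2-yl)oxiran-2-yl]methoxy}silane; 7 3,3,3-triethoxyprop-1-yne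
Product: 9 ethyl (4S,5S)-5-hydroxy-4-(prop-1-en-2-yl)-6-[(triethylsilyl)oxy]hex-2-ynoate, via orthoester 8 (not isolated)
Conditions: 7, n-BuLi, THF, −78 °C; BF3·OEt2; then 6, −78 °C; then aq. citric acid (pH 4), 0 °C
Reagents that add atoms: water, O
Why: Lewis acid-mediated SN2 opening of an epoxide by a lithium acetylide; attack should occur at the allylic epoxide carbon C5 (activated by the isopropenyl group, while C6 is deactivated by the silyloxymethyl group) with inversion, which sets C5 anti to the C6 hydroxyl, and the mild acid turns the orthoester into the ethyl ester.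

Step 6
Reactants: 9 ethyl (4S,5S)-5-hydroxy-4-(prop-1-en-2-yl)-6-[(triethylsilyl)oxy]hex-2-ynoate
Product: 11 (5S,6S)-4-methyl-5-(prop-1-en-2-yl)-6-{[(triethylsilyl)oxy]methyl}-5,6-dihydro-2H-pyran-2-one, via hydroxy enoate 10 (not isolated)
Conditions: MeLi, CuI, THF, −78 °C; AcOH at −78 °C; then rt
Reagents that add atoms: lithium dimethylcuprate, [Li+].C[Cu-]C (made from methyllithium, [Li]C, and CuI)
Why: conjugate addition of a Gilman cuprate to an ynoate is a syn carbocupration, so after cold protonation the ester stands cis to C5 and only this isomer can lactonise with the C6 hydroxyl; the δ-lactone locks the (Z)-trisubstituted C1=C10 alkene.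

Step 7
Reactants: 11 (5S,6S)-4-methyl-5-(prop-1-en-2-yl)-6-{[(triethylsilyl)oxy]methyl}-5,6-dihydro-2H-pyran-2-one
Product: 12 (2Z,4S,5S)-3-methyl-4-(prop-1-en-2-yl)-6-[(triethylsilyl)oxy]hex-2-ene-1,5-diol
Conditions: i-Bu2AlH (excess), CH2Cl2, −78 to 0 °C; aq. potassium sodium tartrate work-up
Reagents that add atoms: none
Why: hydride reduction of the unsaturated lactone at the carbonyl group (1,2-reduction) opens the ring to the (Z)-allylic alcohol and the C6 alcohol without touching the alkene geometry or the stereocentres.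

Step 8
Reactants: 12 (2Z,4S,5S)-3-methyl-4-(prop-1-en-2-yl)-6-[(triethylsilyl)oxy]hex-2-ene-1,5-diol
Product: 13 (2Z,4S,5S)-3-methyl-4-(prop-1-en-2-yl)-6-[(triethylsilyl)oxy]hex-2-ene-1,5-diyl diacetate
Conditions: Ac2O, pyridine, DMAP (cat.), CH2Cl2, rt
Reagents that add atoms: acetic anhydride, CC(=O)OC(C)=O
Why: acetylation of both hydroxyls; one acetate is the C6 acetate of the target, the other turns the allylic alcohol into a leaving group.

Step 9
Reactants: 13 (2Z,4S,5S)-3-methyl-4-(prop-1-en-2-yl)-6-[(triethylsilyl)oxy]hex-2-ene-1,5-diyl diacetate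
Product: 14 (2S,3S,4Z)-4-methyl-3-(prop-1-en-2-yl)-6-(4,4,5,5-tetramethyl-1,3,2-dioxaborolan-2-yl)-1-[(triethylsilyl)oxy]hex-4-en-2-yl acetate
Conditions: B2pin2, Ni(cod)2 (cat.), PCy3 (cat.), EtOAc, rt
Reagents that add atoms: bis(pinacolato)diboron, CC1(C)OB(OC1(C)C)B1OC(C)(C)C(C)(C)O1
Why: nickel-catalysed borylation of an allylic acetate (π-allyl nickel acetate, transmetalation with the diboron, C–B bond formation at the primary terminus); the 1,1-disubstituted allyl terminus cannot exchange its substituents by σ-allyl rotation, so the (Z)-geometry should be retained, and the second acetate is not allylic and stays.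

Step 10
Reactants: 14 (2S,3S,4Z)-4-methyl-3-(prop-1-en-2-yl)-6-(4,4,5,5-tetramethyl-1,3,2-dioxaborolan-2-yl)-1-[(triethylsilyl)oxy]hex-4-en-2-yl acetate
Product: 15 (2S,3S,4Z)-4-methyl-1-oxo-3-(prop-1-en-2-yl)-6-(4,4,5,5-tetramethyl-1,3,2-dioxaborolan-2-yl)hex-4-en-2-yl acetate
Conditions: (COCl)2, DMSO, CH2Cl2, −78 °C; then Et3N, −78 to −30 °C
Reagents that add atoms: none
Why: Swern oxidation, which converts primary triethylsilyl ethers directly into aldehydes; the cold non-aqueous conditions should spare the allylboronate, and the aldehyde is used at once to avoid epimerisation next to the acetate.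

Step 11
Reactants: 16 ethane-1,2-diol
Product: 17 2-[(triethylsilyl)oxy]ethan-1-ol
Conditions: Et3SiCl, imidazole, 16 (excess), THF, 0 °C
Reagents that add atoms: chlorotriethylsilane, CC[Si](Cl)(CC)CC
Why: monosilylation of a symmetrical diol used in excess; no selectivity issue beyond statistics.

Step 12
Reactants: 18 methyl 2-[bis(2,2,2-trifluoroethoxy)phosphoryl]acetate; 19 formaldehyde (as paraformaldehyde)
Product: 20 methyl 2-[bis(2,2,2-trifluoroethoxy)phosphoryl]prop-2-enoate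
Conditions: (CH2O)n, piperidine (cat.), AcOH (cat.), PhMe, reflux with removal of water
Reagents that add atoms: none
Why: Knoevenagel condensation of the active methylene compound with formaldehyde (methylenation), run without alcohol solvent to keep the trifluoroethyl phosphonate esters.

Step 13
Reactants: 20 methyl 2-[bis(2,2,2-trifluoroethoxy)phosphoryl]prop-2-enoate; 17 2-[(triethylsilyl)oxy]ethan-1-ol
Product: 21 methyl 2-[bis(2,2,2-trifluoroethoxy)phosphoryl]-3-{2-[(triethylsilyl)oxy]ethoxy}propanoate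
Conditions: NaH (cat.), THF, 0 °C
Reagents that add atoms: none
Why: oxa-Michael addition of the primary alcohol to the doubly activated alkene under alkoxide catalysis; the product is racemic at a centre that is lost in step 14.

Step 14
Reactants: 15 (2S,3S,4Z)-4-methyl-1-oxo-3-(prop-1-en-2-yl)-6-(4,4,5,5-tetramethyl-1,3,2-dioxaborolan-2-yl)hex-4-en-2-yl acetate; 21 methyl 2-[bis(2,2,2-trifluoroethoxy)phosphoryl]-3-{2-[(triethylsilyl)oxy]ethoxy}propanoate
Product: 22 methyl (2Z,4R,5S,6Z)-4-(acetyloxy)-6-methyl-5-(prop-1-en-2-yl)-8-(4,4,5,5-tetramethyl-1,3,2-dioxaborolan-2-yl)-2-({2-[(triethylsilyl)oxy]ethoxy}methyl)octa-2,6-dienoate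
Conditions: 21, KN(SiMe3)2, 18-crown-6, THF, −78 °C; then 15, −78 °C
Reagents that add atoms: none
Why: Still–Gennari olefination; the bis(trifluoroethyl) phosphonate eliminates fast from the kinetic adduct and should give the (Z)-enoate with C6 cis to the ester, the geometry that the chair transition state of step 17 needs.

Step 15
Reactants: 22 methyl (2Z,4R,5S,6Z)-4-(acetyloxy)-6-methyl-5-(prop-1-en-2-yl)-8-(4,4,5,5-tetramethyl-1,3,2-dioxaborolan-2-yl)-2-({2-[(triethylsilyl)oxy]ethoxy}methyl)octa-2,6-dienoate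
Product: 23 methyl (2Z,4R,5S,6Z)-4-(acetyloxy)-6-methyl-2-[(2-oxoethoxy)methyl]-5-(prop-1-en-2-yl)-8-(4,4,5,5-tetramethyl-1,3,2-dioxaborolan-2-yl)octa-2,6-dienoate
Conditions: (COCl)2, DMSO, CH2Cl2, −78 °C; then Et3N, −78 to −30 °C
Reagents that add atoms: none
Why: second Swern oxidation of a primary triethylsilyl ether directly to the aldehyde; ester, acetate, boronate and the alkenes should be inert at −78 °C.

Step 16
Reactants: 23 methyl (2Z,4R,5S,6Z)-4-(acetyloxy)-6-methyl-2-[(2-oxoethoxy)methyl]-5-(prop-1-en-2-yl)-8-(4,4,5,5-tetramethyl-1,3,2-dioxaborolan-2-yl)octa-2,6-dienoate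
Product: 24 methyl (2Z,4R,5S,6Z)-4-(acetyloxy)-6-methyl-5-(prop-1-en-2-yl)-8-(4,4,5,5-tetramethyl-1,3,2-dioxaborolan-2-yl)-2-[({(Z)-2-[(triethylsilyl)oxy]ethenyl}oxy)methyl]octa-2,6-dienoate
Conditions: Et3SiOTf, Et3N, CH2Cl2, −78 °C
Reagents that add atoms: triethylsilyl trifluoromethanesulfonate, CC[Si](CC)(CC)OS(=O)(=O)C(F)(F)F
Why: soft enolisation and O-silylation of the aldehyde; α-alkoxy aldehydes should give mainly the (Z)-1,2-dioxygenated enol ether (cis effect), and the product is used promptly.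

Step 17
Reactants: 24 methyl (2Z,4R,5S,6Z)-4-(acetyloxy)-6-methyl-5-(prop-1-en-2-yl)-8-(4,4,5,5-tetramethyl-1,3,2-dioxaborolan-2-yl)-2-[({(Z)-2-[(triethylsilyl)oxy]ethenyl}oxy)methyl]octa-2,6-dienoate
Product: 27 methyl 2-[(1S,2S,3S,4S,5S,6R)-2-(acetyloxy)-4-ethenyl-5-hydroxy-4-methyl-3-(prop-1-en-2-yl)-6-[(triethylsilyl)oxy]cyclohexyl]prop-2-enoate, via Claisen aldehyde 25 (not isolated), via cyclohexyl borate 26 (not isolated)
Conditions: PhMe (high dilution), 2,6-lutidine (cat.), 105 °C; then aq. NaHCO3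
Reagents that add atoms: none
Why: On heating, 24 should undergo a Claisen [3,3] sigmatropic rearrangement (closest known types: thermal Claisen rearrangement of silyl enol ethers of α-allyloxy carbonyl compounds and of 2-(alkoxycarbonyl)allyl vinyl ethers) that forms C7–C8, creates the C11=C13 methylene and releases C9 as an aldehyde, which the (Z)-allylboronate then captures in an intramolecular allylboration (closest known type: cyclisation of ω-oxo allylboronates) that forms C9–C10 and the vinyl group. No ring is closed in the sigmatropic event; the carbocycle closes in a 6-exo-trig mode, the aldehyde carbon being attacked by the γ-carbon of the allylboronate through two fused chair transition states. The anti relation of C7 and C8 follows from the chair transition state of the (Z)-enol ether (silyloxy axial) with the (2Z)-enoate (C6 equatorial), and the sense at C7 comes from C6, whose hydrogen eclipses the alkene to avoid A(1,3) strain with the cis ester so that the new bond forms anti to the bulky C5 branch. C9 and C10 follow from the (Z)-geometry of the allylboronate in the closed chair (C5 axial on the boron-containing ring, hence O9 axial and cis to the new vinyl group, methyl axial), with the C5, C7 and C8 substituents equatorial on the forming cyclohexane. The step needs rearrangement before allylation and attack of the boronate on the aldehyde only; the first is secured because the aldehyde does not exist before the rearrangement, the second because pinacol allylboronates do not add to esters, acetates or enol ethers.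

Step 18
Reactants: 27 methyl 2-[(1S,2S,3S,4S,5S,6R)-2-(acetyloxy)-4-ethenyl-5-hydroxy-4-methyl-3-(prop-1-en-2-yl)-6-[(triethylsilyl)oxy]cyclohexyl]prop-2-enoate
Product: 29 (3aS,4S,5S,6S,7S,7aR)-6-ethenyl-7-hydroxy-6-methyl-3-methylidene-2-oxo-5-(prop-1-en-2-yl)octahydro-1-benzofuran-4-yl acetate, via diol ester 28 (not isolated)
Conditions: TsOH·H2O (cat.), MeOH–CH2Cl2, 0 °C to rt
Reagents that add atoms: none
Why: acid-catalysed methanolysis of the silyl ether followed by lactonisation (transesterification); only the C8 hydroxyl can form a five-membered lactone with the C7 acrylate (the axial C9 hydroxyl is trans-1,3 to it), which leaves C9–OH as the only free hydroxyl.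

Step 19
Reactants: 29 (3aS,4S,5S,6S,7S,7aR)-6-ethenyl-7-hydroxy-6-methyl-3-methylidene-2-oxo-5-(prop-1-en-2-yl)octahydro-1-benzofuran-4-yl acetate; 30 (2Z)-2-methylbut-2-enoic acid (angelic acid)
Product: 32 (3aS,4S,5S,6S,7S,7aR)-4-(acetyloxy)-6-ethenyl-6-methyl-3-methylidene-2-oxo-5-(prop-1-en-2-yl)octahydro-1-benzofuran-7-yl (2Z)-2-methylbut-2-enoate, via mixed anhydride 31 (not isolated)
Conditions: 30, 2,4,6-trichlorobenzoyl chloride, Et3N, PhMe, rt; then 29, 80 °C
Reagents that add atoms: none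
Why: Yamaguchi-type mixed anhydride esterification run without a nucleophilic catalyst, conditions under which the (Z)-acid should not isomerise to the tiglate; the C9 hydroxyl is the only nucleophile left.

Step 20
Reactants: 32 (3aS,4S,5S,6S,7S,7aR)-4-(acetyloxy)-6-ethenyl-6-methyl-3-methylidene-2-oxo-5-(prop-1-en-2-yl)octahydro-1-benzofuran-7-yl (2Z)-2-methylbut-2-enoate
Product: 34 (3aS,4S,5R,6S,7S,7aR)-4-(acetyloxy)-6-ethenyl-6-methyl-3-methylidene-2-oxo-5-(3-oxoprop-1-en-2-yl)octahydro-1-benzofuran-7-yl (2Z)-2-methylbut-2-enoate, via allylic alcohol 33 (not isolated)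
Conditions: SeO2 (cat.), t-BuOOH, CH2Cl2, rt; then MnO2, CH2Cl2, rt
Reagents that add atoms: tert-butyl hydroperoxide, CC(C)(C)OO (oxygen relayed by SeO2)
Why: Riley allylic oxidation (ene reaction, then [2,3] shift) of the methyl group of the isopropenyl unit, the only electron-rich alkene with allylic hydrogens, followed by MnO2 oxidation of the allylic alcohol to the enal; the conjugated and the monosubstituted alkenes should not react.

**Compound list**

1 | 2-bromoprop-1-ene | C=C(C)Br | starting material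
2 | prop-2-yn-1-ol | C#CCO | starting material
3 | 4-methylpent-4-en-2-yn-1-ol | C=C(C)C#CCO | intermediate
4 | (2Z)-4-methylpenta-2,4-dien-1-ol | C=C(C)/C=C\CO | intermediate
5 | [(2R,3S)-3-(prop-1-en-2-yl)oxiran-2-yl]methanol | OC[C@H]1O[C@H]1C(C)=C | intermediate
6 | triethyl{[(2R,3S)-3-(prop-1-en-2-yl)oxiran-2-yl]methoxy}silane | CC[Si](CC)(CC)OC[C@H]1O[C@H]1C(C)=C | intermediate
7 | 3,3,3-triethoxyprop-1-yne | C#CC(OCC)(OCC)OCC | starting material
8 | (2S,3S)-6,6,6-triethoxy-3-(prop-1-en-2-yl)-1-[(triethylsilyl)oxy]hex-4-yn-2-ol (not isolated) | CC[Si](CC)(CC)OC[C@@H](O)[C@@H](C(C)=C)C#CC(OCC)(OCC)OCC | intermediate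
9 | ethyl (4S,5S)-5-hydroxy-4-(prop-1-en-2-yl)-6-[(triethylsilyl)oxy]hex-2-ynoate | CC[Si](CC)(CC)OC[C@@H](O)[C@@H](C(C)=C)C#CC(=O)OCC | intermediate
10 | ethyl (2Z,4S,5S)-5-hydroxy-3-methyl-4-(prop-1-en-2-yl)-6-[(triethylsilyl)oxy]hex-2-enoate (not isolated) | CC[Si](CC)(CC)OC[C@@H](O)[C@@H](C(C)=C)/C(C)=C\C(=O)OCC | intermediate
11 | (5S,6S)-4-methyl-5-(prop-1-en-2-yl)-6-{[(triethylsilyl)oxy]methyl}-5,6-dihydro-2H-pyran-2-one | CC[Si](CC)(CC)OC[C@H]1OC(=O)C=C(C)[C@@H]1C(C)=C | intermediate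
12 | (2Z,4S,5S)-3-methyl-4-(prop-1-en-2-yl)-6-[(triethylsilyl)oxy]hex-2-ene-1,5-diol | OC/C=C(/C)[C@H](C(C)=C)[C@H](O)CO[Si](CC)(CC)CC | intermediate
13 | (2Z,4S,5S)-3-methyl-4-(prop-1-en-2-yl)-6-[(triethylsilyl)oxy]hex-2-ene-1,5-diyl diacetate | CC(=O)OC/C=C(/C)[C@H](C(C)=C)[C@H](OC(C)=O)CO[Si](CC)(CC)CC | intermediate
14 | (2S,3S,4Z)-4-methyl-3-(prop-1-en-2-yl)-6-(4,4,5,5-tetramethyl-1,3,2-dioxaborolan-2-yl)-1-[(triethylsilyl)oxy]hex-4-en-2-yl acetate | CC1(C)OB(C/C=C(/C)[C@H](C(C)=C)[C@H](OC(C)=O)CO[Si](CC)(CC)CC)OC1(C)C | intermediate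
15 | (2S,3S,4Z)-4-methyl-1-oxo-3-(prop-1-en-2-yl)-6-(4,4,5,5-tetramethyl-1,3,2-dioxaborolan-2-yl)hex-4-en-2-yl acetate | CC1(C)OB(C/C=C(/C)[C@H](C(C)=C)[C@H](OC(C)=O)C=O)OC1(C)C | intermediate
16 | ethane-1,2-diol | OCCO | starting material
17 | 2-[(triethylsilyl)oxy]ethan-1-ol | CC[Si](CC)(CC)OCCO | intermediate
18 | methyl 2-[bis(2,2,2-trifluoroethoxy)phosphoryl]acetate | COC(=O)CP(=O)(OCC(F)(F)F)OCC(F)(F)F | starting material
19 | formaldehyde (used as paraformaldehyde) | C=O | starting material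
20 | methyl 2-[bis(2,2,2-trifluoroethoxy)phosphoryl]prop-2-enoate | COC(=O)C(=C)P(=O)(OCC(F)(F)F)OCC(F)(F)F | intermediate
21 | methyl 2-[bis(2,2,2-trifluoroethoxy)phosphoryl]-3-{2-[(triethylsilyl)oxy]ethoxy}propanoate (racemic) | COC(=O)C(COCCO[Si](CC)(CC)CC)P(=O)(OCC(F)(F)F)OCC(F)(F)F | intermediate
22 | methyl (2Z,4R,5S,6Z)-4-(acetyloxy)-6-methyl-5-(prop-1-en-2-yl)-8-(4,4,5,5-tetramethyl-1,3,2-dioxaborolan-2-yl)-2-({2-[(triethylsilyl)oxy]ethoxy}methyl)octa-2,6-dienoate | CC1(C)OB(C/C=C(/C)[C@H](C(C)=C)[C@H](OC(C)=O)/C=C(\C(=O)OC)COCCO[Si](CC)(CC)CC)OC1(C)C | intermediate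
23 | methyl (2Z,4R,5S,6Z)-4-(acetyloxy)-6-methyl-2-[(2-oxoethoxy)methyl]-5-(prop-1-en-2-yl)-8-(4,4,5,5-tetramethyl-1,3,2-dioxaborolan-2-yl)octa-2,6-dienoate | CC1(C)OB(C/C=C(/C)[C@H](C(C)=C)[C@H](OC(C)=O)/C=C(\C(=O)OC)COCC=O)OC1(C)C | intermediate
24 | methyl (2Z,4R,5S,6Z)-4-(acetyloxy)-6-methyl-5-(prop-1-en-2-yl)-8-(4,4,5,5-tetramethyl-1,3,2-dioxaborolan-2-yl)-2-[({(Z)-2-[(triethylsilyl)oxy]ethenyl}oxy)methyl]octa-2,6-dienoate | CC1(C)OB(C/C=C(/C)[C@H](C(C)=C)[C@H](OC(C)=O)/C=C(\C(=O)OC)CO/C=C\O[Si](CC)(CC)CC)OC1(C)C | intermediate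
25 | methyl (3S,4S,5S,6Z)-4-(acetyloxy)-6-methyl-2-methylidene-3-{(1R)-2-oxo-1-[(triethylsilyl)oxy]ethyl}-5-(prop-1-en-2-yl)-8-(4,4,5,5-tetramethyl-1,3,2-dioxaborolan-2-yl)oct-6-enoate (not isolated) | CC1(C)OB(C/C=C(/C)[C@H](C(C)=C)[C@H](OC(C)=O)[C@H](C(=C)C(=O)OC)[C@@H](O[Si](CC)(CC)CC)C=O)OC1(C)C | intermediate
26 | methyl 2-[(1S,2S,3S,4S,5S,6R)-2-(acetyloxy)-4-ethenyl-4-methyl-3-(prop-1-en-2-yl)-5-[(4,4,5,5-tetramethyl-1,3,2-dioxaborolan-2-yl)oxy]-6-[(triethylsilyl)oxy]cyclohexyl]prop-2-enoate (not isolated) | C=C[C@]1(C)[C@H](OB2OC(C)(C)C(C)(C)O2)[C@H](O[Si](CC)(CC)CC)[C@@H](C(=C)C(=O)OC)[C@@H](OC(C)=O)[C@H]1C(C)=C | intermediate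
27 | methyl 2-[(1S,2S,3S,4S,5S,6R)-2-(acetyloxy)-4-ethenyl-5-hydroxy-4-methyl-3-(prop-1-en-2-yl)-6-[(triethylsilyl)oxy]cyclohexyl]prop-2-enoate | C=C[C@]1(C)[C@H](O)[C@H](O[Si](CC)(CC)CC)[C@@H](C(=C)C(=O)OC)[C@@H](OC(C)=O)[C@H]1C(C)=C | intermediate
28 | methyl 2-[(1R,2S,3S,4S,5S,6R)-2-(acetyloxy)-4-ethenyl-5,6-dihydroxy-4-methyl-3-(prop-1-en-2-yl)cyclohexyl]prop-2-enoate (same spatial arrangement as 27; not isolated) | C=C[C@]1(C)[C@H](O)[C@H](O)[C@@H](C(=C)C(=O)OC)[C@@H](OC(C)=O)[C@H]1C(C)=C | intermediate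
29 | (3aS,4S,5S,6S,7S,7aR)-6-ethenyl-7-hydroxy-6-methyl-3-methylidene-2-oxo-5-(prop-1-en-2-yl)octahydro-1-benzofuran-4-yl acetate | C=C[C@]1(C)[C@H](O)[C@@H]2OC(=O)C(=C)[C@H]2[C@@H](OC(C)=O)[C@H]1C(C)=C | intermediate
30 | (2Z)-2-methylbut-2-enoic acid (angelic acid) | C/C=C(/C)C(=O)O | starting material
31 | (2Z)-2-methylbut-2-enoic 2,4,6-trichlorobenzoic anhydride (not isolated) | C/C=C(/C)C(=O)OC(=O)c1c(Cl)cc(Cl)cc1Cl | intermediate
32 | (3aS,4S,5S,6S,7S,7aR)-4-(acetyloxy)-6-ethenyl-6-methyl-3-methylidene-2-oxo-5-(prop-1-en-2-yl)octahydro-1-benzofuran-7-yl (2Z)-2-methylbut-2-enoate | C=C[C@]1(C)[C@H](OC(=O)/C(C)=C\C)[C@@H]2OC(=O)C(=C)[C@H]2[C@@H](OC(C)=O)[C@H]1C(C)=C | intermediate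
33 | (3aS,4S,5S,6S,7S,7aR)-4-(acetyloxy)-6-ethenyl-5-(3-hydroxyprop-1-en-2-yl)-6-methyl-3-methylidene-2-oxooctahydro-1-benzofuran-7-yl (2Z)-2-methylbut-2-enoate (not isolated) | C=C[C@]1(C)[C@H](OC(=O)/C(C)=C\C)[C@@H]2OC(=O)C(=C)[C@H]2[C@@H](OC(C)=O)[C@H]1C(=C)CO | intermediate
34 | (3aS,4S,5R,6S,7S,7aR)-4-(acetyloxy)-6-ethenyl-6-methyl-3-methylidene-2-oxo-5-(3-oxoprop-1-en-2-yl)octahydro-1-benzofuran-7-yl (2Z)-2-methylbut-2-enoate | C=C[C@]1(C)[C@H](OC(=O)/C(C)=C\C)[C@@H]2OC(=O)C(=C)[C@H]2[C@@H](OC(C)=O)[C@H]1C(=C)C=O | target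

**Count**

Total step count: 20. Longest linear sequence: 17 steps (steps 1–10 and 14–20, from 2-bromoprop-1-ene); steps 11–13 form the side branch to phosphonate 21.

**Steps most likely to fail**

1. Step 17. The facial selectivity of the sigmatropic shift at C7 may be poor, because the steric preference for bond formation anti to the C5 branch is opposed by the electronic preference for bond formation anti to the allylic C6–O bond. Long heating may also erode the allylboronate before it is used.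
   Fallback (sets out from 13, comes back at 27): the boron is introduced only after the rearrangement, so that the rearranged aldehyde can be isolated and its C7 epimers separated. Diacetate 13 is oxidised under Swern conditions to (2S,3S,4Z)-6-(acetyloxy)-4-methyl-1-oxo-3-(prop-1-en-2-yl)hex-4-en-2-yl acetate F1. Still–Gennari olefination of F1 with 21 should give methyl (2Z,4R,5S,6Z)-4,8-bis(acetyloxy)-6-methyl-5-(prop-1-en-2-yl)-2-({2-[(triethylsilyl)oxy]ethoxy}methyl)octa-2,6-dienoate F2. A second Swern oxidation gives methyl (2Z,4R,5S,6Z)-4,8-bis(acetyloxy)-6-methyl-2-[(2-oxoethoxy)methyl]-5-(prop-1-en-2-yl)octa-2,6-dienoate F3, and Et3SiOTf with Et3N gives the enol ether methyl (2Z,4R,5S,6Z)-4,8-bis(acetyloxy)-6-methyl-5-(prop-1-en-2-yl)-2-[({(Z)-2-[(triethylsilyl)oxy]ethenyl}oxy)methyl]octa-2,6-dienoate F4. Heating F4 in PhMe should give the stable Claisen product methyl (3S,4S,5S,6Z)-4,8-bis(acetyloxy)-6-methyl-2-methylidene-3-{(1R)-2-oxo-1-[(triethylsilyl)oxy]ethyl}-5-(prop-1-en-2-yl)oct-6-enoate F5, which is purified. B2pin2 with catalytic Pd2(dba)3 in DMSO at 40 °C then borylates the only allylic acetate of F5 in the presence of the aldehyde (palladium-catalysed allylic borylation with allylboration in the same pot). The transient allylboronate is 25, which cyclises to 26 and gives 27 on work-up.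

2. Step 19. Acylation of the hindered axial C9 hydroxyl next to the quaternary C10 may be slow, which leaves time for (Z)-to-(E) isomerisation of the activated acid to the tiglate.
   Fallback (sets out from 29, comes back at 32): the (Z)-alkene is built on the ester instead of being carried through the acylation. Alcohol 29 is esterified with 2-[bis(2,2,2-trifluoroethoxy)phosphoryl]propanoic acid (DCC, DMAP, CH2Cl2), an acyl donor that cannot isomerise and can be forced, to give (3aS,4S,5S,6S,7S,7aR)-4-(acetyloxy)-6-ethenyl-6-methyl-3-methylidene-2-oxo-5-(prop-1-en-2-yl)octahydro-1-benzofuran-7-yl 2-[bis(2,2,2-trifluoroethoxy)phosphoryl]propanoate F6 (mixture of epimers at the phosphonate carbon). Still–Gennari olefination of F6 with acetaldehyde (KN(SiMe3)2, 18-crown-6, THF, −78 °C) should give the (Z)-2-methylbut-2-enoate 32.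

3. Step 20. The selenium oxidation may over-oxidise, attack the allylic C5–H, or isomerise the angelate.
   Fallback (sets out from 32, comes back at 34): a Schenck ene reaction of the isopropenyl group with singlet oxygen (O2, tetraphenylporphyrin, visible light, CH2Cl2) should give the hydroperoxide (3aS,4S,5S,6S,7S,7aR)-4-(acetyloxy)-6-ethenyl-5-(3-hydroperoxyprop-1-en-2-yl)-6-methyl-3-methylidene-2-oxooctahydro-1-benzofuran-7-yl (2Z)-2-methylbut-2-enoate F7. Dehydration of F7 with Ac2O and pyridine (Kornblum–DeLaMare type) gives enal 34.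

Further compounds
F1 | step 17 | (2S,3S,4Z)-6-(acetyloxy)-4-methyl-1-oxo-3-(prop-1-en-2-yl)hex-4-en-2-yl acetate | CC(=O)OC/C=C(/C)[C@H](C(C)=C)[C@H](OC(C)=O)C=O
F2 | step 17 | methyl (2Z,4R,5S,6Z)-4,8-bis(acetyloxy)-6-methyl-5-(prop-1-en-2-yl)-2-({2-[(triethylsilyl)oxy]ethoxy}methyl)octa-2,6-dienoate | CC(=O)OC/C=C(/C)[C@H](C(C)=C)[C@H](OC(C)=O)/C=C(\C(=O)OC)COCCO[Si](CC)(CC)CC
F3 | step 17 | methyl (2Z,4R,5S,6Z)-4,8-bis(acetyloxy)-6-methyl-2-[(2-oxoethoxy)methyl]-5-(prop-1-en-2-yl)octa-2,6-dienoate | CC(=O)OC/C=C(/C)[C@H](C(C)=C)[C@H](OC(C)=O)/C=C(\C(=O)OC)COCC=O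
F4 | step 17 | methyl (2Z,4R,5S,6Z)-4,8-bis(acetyloxy)-6-methyl-5-(prop-1-en-2-yl)-2-[({(Z)-2-[(triethylsilyl)oxy]ethenyl}oxy)methyl]octa-2,6-dienoate | CC(=O)OC/C=C(/C)[C@H](C(C)=C)[C@H](OC(C)=O)/C=C(\C(=O)OC)CO/C=C\O[Si](CC)(CC)CC
F5 | step 17 | methyl (3S,4S,5S,6Z)-4,8-bis(acetyloxy)-6-methyl-2-methylidene-3-{(1R)-2-oxo-1-[(triethylsilyl)oxy]ethyl}-5-(prop-1-en-2-yl)oct-6-enoate | CC(=O)OC/C=C(/C)[C@H](C(C)=C)[C@H](OC(C)=O)[C@H](C(=C)C(=O)OC)[C@@H](O[Si](CC)(CC)CC)C=O
F6 | step 19 | (3aS,4S,5S,6S,7S,7aR)-4-(acetyloxy)-6-ethenyl-6-methyl-3-methylidene-2-oxo-5-(prop-1-en-2-yl)octahydro-1-benzofuran-7-yl 2-[bis(2,2,2-trifluoroethoxy)phosphoryl]propanoate | C=C[C@]1(C)[C@H](OC(=O)C(C)P(=O)(OCC(F)(F)F)OCC(F)(F)F)[C@@H]2OC(=O)C(=C)[C@H]2[C@@H](OC(C)=O)[C@H]1C(C)=C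
F7 | step 20 | (3aS,4S,5S,6S,7S,7aR)-4-(acetyloxy)-6-ethenyl-5-(3-hydroperoxyprop-1-en-2-yl)-6-methyl-3-methylidene-2-oxooctahydro-1-benzofuran-7-yl (2Z)-2-methylbut-2-enoate | C=C[C@]1(C)[C@H](OC(=O)/C(C)=C\C)[C@@H]2OC(=O)C(=C)[C@H]2[C@@H](OC(C)=O)[C@H]1C(=C)COO
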